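**Retrosynthetic overview**

1. Ring labels: A = 4-hydroxystyryl arene, B/C = benzo and dihydrofuran rings of the styryl-bearing dihydrobenzofuran (O1, C2, C3, C3a–C7a), D = aryl on C2, E/F = benzo and dihydrofuran rings of the second dihydrobenzofuran, G = resorcinol ring, H = aryl on C2 of ring F. The last step frees seven phenols from the heptakis(methoxymethyl) ether 25.
2. Key disconnection: ring C is opened at O1–C7a and at C2–C3, giving 4-(methoxymethoxy)benzaldehyde 17 and the diarylmethane 22, whose ring B carries a homochiral p-tolylsulfinyl group on C7a.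
3. Enabling feature: C3 is a diarylmethane carbon bonded to C3a, next to C7a. A sulfinyl group on C7a acidifies C3–H, relays its chirality to C3 through a lithium chelate, and is then the leaving group that the new alkoxide displaces, so it is gone when ring C closes.
4. 22 comes from a Negishi union (C3–C5 of ring E) of the laterally metallated tolyl sulfoxide 19 (rings A, B) with bromide 12 (rings E–H). 12 comes from an enantioselective rhodium carbene C–H insertion (ring F), then BBr3 demethylation with cis-to-trans epimerisation at C2 of ring F.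
5. Ring order: F (step 5), then C (step 13). Rings A, B, D, E, G and H are bought as arenes.

Key step: step 13

Assumption: the facial sense of Rh2(R-PTAD)4 in step 5 and of the (S)-sulfinyl group in step 13 is taken to give the configurations drawn (3R in ring F, 3S in ring C); if either proved opposite, the enantiomeric catalyst or (1S,2R,5S)-menthyl (R)-p-toluenesulfinate would be used with nothing else changed.

**Route**

Step 1
Reactants: 1 5-bromo-2-hydroxy-3-methoxybenzaldehyde; 2 1-(chloromethyl)-4-methoxybenzene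
Product: 3 5-bromo-3-methoxy-2-[(4-methoxyphenyl)methoxy]benzaldehyde
Conditions: K2CO3, DMF, 60 °C
Reagents that add atoms: none
Why: Williamson ether synthesis; the acidic salicylaldehyde phenol should be alkylated cleanly by the reactive benzylic chloride.

Step 2
Reactants: 4 1-bromo-3,5-dimethoxybenzene; 3 5-bromo-3-methoxy-2-[(4-methoxyphenyl)methoxy]benzaldehyde
Product: 6 {5-bromo-3-methoxy-2-[(4-methoxyphenyl)methoxy]phenyl}(3,5-dimethoxyphenyl)methanol (racemic), via aryl Grignard reagent 5 (not isolated)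
Conditions: Mg, I2 (cat.), THF, 65 °C; then 3, THF, 0 °C; NH4Cl (aq)
Reagents that add atoms: none
Why: Grignard addition to an aldehyde; the reagent is formed before 3 is added, so the aryl bromide of 3 stays intact, and the carbinol centre is removed in step 3.

Step 3
Reactants: 6 the diaryl carbinol
Product: 7 {5-bromo-3-methoxy-2-[(4-methoxyphenyl)methoxy]phenyl}(3,5-dimethoxyphenyl)methanone
Conditions: MnO2, CH2Cl2, 20 °C
Reagents that add atoms: none
Why: MnO2 oxidation of a doubly benzylic alcohol to the benzophenone, mild enough for the benzylic ether.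

Step 4
Reactants: 7 the benzophenone
Product: 8 hydrazone of 7 (C=N–NH2, E/Z mixture)
Conditions: N2H4·H2O, AcOH (cat.), EtOH, 80 °C
Reagents that add atoms: hydrazine (as hydrate), NN
Why: hydrazone condensation of a diaryl ketone; the C=N geometry is irrelevant because both isomers give the same diazo compound.

Step 5
Reactants: 8 the hydrazone
Product: 10 (2S,3R)-5-bromo-3-(3,5-dimethoxyphenyl)-7-methoxy-2-(4-methoxyphenyl)-2,3-dihydro-1-benzofuran (2,3-cis), via diazo compound 9 (not isolated)
Conditions: MnO2, CH2Cl2, 0 °C, filter; Rh2(R-PTAD)4 (1 mol %), CH2Cl2, 0 °C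
Reagents that add atoms: none
Why: hydrazone oxidation to a diaryldiazomethane followed by enantioselective intramolecular C–H insertion of a donor/donor rhodium carbene into the benzylic ether C–H, which closes ring F; the chiral carboxylate ligands select the carbene face (C3) and the concerted insertion should place the two aryl groups cis (C2).

Step 6
Reactants: 10 the cis tetramethyl ether
Product: 11 5-[(2R,3R)-5-bromo-7-hydroxy-2-(4-hydroxyphenyl)-2,3-dihydro-1-benzofuran-3-yl]benzene-1,3-diol (2,3-trans)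
Conditions: BBr3, CH2Cl2, −78 to 0 °C; H2O
Reagents that add atoms: none
Why: Lewis-acid cleavage of aryl methyl ethers; the same reagent reversibly ionises the benzylic C2–O bond (stabilised by the para-oxygen of ring H), so ring F should reclose to the thermodynamically favoured trans isomer while C3 is untouched.

Step 7
Reactants: 11 the trans tetraphenol
Product: 12 (2R,3R)-5-bromo-3-[3,5-bis(methoxymethoxy)phenyl]-7-(methoxymethoxy)-2-[4-(methoxymethoxy)phenyl]-2,3-dihydro-1-benzofuran
Conditions: MOMCl, i-Pr2NEt, CH2Cl2, 0 to 20 °C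
Reagents that add atoms: chloromethyl methyl ether, COCCl
Why: O-alkylation of phenols to methoxymethyl acetals under weakly basic conditions that should not open ring F.

Step 8
Reactants: 13 3,5-dibromo-4-methylphenol
Product: 14 1,3-dibromo-5-(methoxymethoxy)-2-methylbenzene
Conditions: NaH, DMF, 0 °C; MOMCl
Reagents that add atoms: chloromethyl methyl ether, COCCl
Why: phenoxide O-alkylation (methoxymethyl protection) of a simple phenol.

Step 9
Reactants: 14 the dibromide
Product: 16 1-bromo-5-(methoxymethoxy)-2-methyl-3-[(S)-(4-methylphenyl)sulfinyl]benzene, via aryl Grignard reagent 15 (not isolated)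
Conditions: i-PrMgCl·LiCl, THF, −15 to 0 °C; (1R,2S,5R)-menthyl (S)-p-toluenesulfinate, −40 to 0 °C
Reagents that add atoms: (1R,2S,5R)-menthyl (S)-4-methylbenzenesulfinate, C[C@@H]1CC[C@H]([C@@H](C1)O[S@](=O)c1ccc(C)cc1)C(C)C
Why: bromine–magnesium exchange at one of two equivalent bromines, then Andersen sulfoxide synthesis; substitution at sulfur with inversion sets the (S)-sulfur stereocentre.

Step 10
Reactants: 17 4-(methoxymethoxy)benzaldehyde
Product: 18 1-ethenyl-4-(methoxymethoxy)benzene
Conditions: Ph3PCH3Br, KOt-Bu, THF, 0 to 20 °C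
Reagents that add atoms: methyltriphenylphosphonium bromide, C[P+](c1ccccc1)(c1ccccc1)c1ccccc1.[Br-]
Why: Wittig methylenation of an aromatic aldehyde.

Step 11
Reactants: 16 the bromo sulfoxide; 18 the styrene
Product: 19 5-(methoxymethoxy)-1-{(E)-2-[4-(methoxymethoxy)phenyl]ethenyl}-2-methyl-3-[(S)-(4-methylphenyl)sulfinyl]benzene
Conditions: Pd(OAc)2 (5 mol %), P(o-tol)3, Et3N, DMF, 100 °C
Reagents that add atoms: none
Why: Mizoroki–Heck reaction; syn insertion and syn β-hydride elimination should give the E-stilbene, and the diaryl sulfoxide is configurationally stable at this temperature.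

Step 12
Reactants: 19 the tolyl sulfoxide; 12 the aryl bromide
Product: 22 (2R,3R)-3-[3,5-bis(methoxymethoxy)phenyl]-7-(methoxymethoxy)-2-[4-(methoxymethoxy)phenyl]-5-({4-(methoxymethoxy)-2-[(E)-2-[4-(methoxymethoxy)phenyl]ethenyl]-6-[(S)-(4-methylphenyl)sulfinyl]phenyl}methyl)-2,3-dihydro-1-benzofuran, via benzylic lithium reagent 20 (not isolated), via benzylic zinc chloride 21 (not isolated)
Conditions: LiN(i-Pr)2, THF, −78 °C; ZnCl2, −78 to 0 °C; 12, Pd(OAc)2 (3 mol %), SPhos, THF, 50 °C
Reagents that add atoms: none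
Why: sulfinyl-assisted lateral lithiation of the ortho methyl group, transmetallation to zinc and Negishi cross-coupling with the unhindered aryl bromide; no stereocentre is formed and the sulfur and ring F centres are not touched.

Step 13
Reactants: 22 the diarylmethane sulfoxide; 17 4-(methoxymethoxy)benzaldehyde
Product: 25 heptakis(methoxymethyl) ether of the target, (2S,3S) in ring C and (2R,3R) in ring F, via lithium carbanion 23 (not isolated), via lithium alkoxide 24 (not isolated)
Conditions: LiN(i-Pr)2 (1.05 equiv), THF, −78 °C; 17, −78 °C; DMPU, −78 to 20 °C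
Reagents that add atoms: none
Why: Proposed new method: LiN(i-Pr)2 removes the doubly benzylic C3–H of 22, which is acidified and lithium-chelated by the sulfinyl oxygen on C7a; carbanion 23 adds to the carbonyl carbon of 17 (C2–C3 bond), and alkoxide 24 then attacks C7a of ring B in an ipso nucleophilic aromatic substitution that expels p-toluenesulfenate (O1–C7a bond). The closest known reaction type is the anionic–anionic tandem of 2-(p-tolylsulfinyl)alkylbenzene carbanions with imines, where the amide nitrogen displaces the sulfinyl group to give indolines, together with the base-mediated displacement of aryl sulfoxides by alkoxides; an alkoxide in the intramolecular role is the new element. Ring C is closed by 5-exo attack of oxygen on the arene carbon ortho to the tether, through a Meisenheimer-type (or sulfurane ligand-coupling) transition state. C3 is set by the sulfur stereocentre, because the lithium held by the sulfinyl oxygen delivers the aldehyde to one face of the carbanion, and C2 should be set trans to the ring E aryl group because the anti arrangement of the two aryl groups reaches the closure geometry more easily while the addition is still reversible. The step needs deprotonation at C3 rather than at C3 of ring F or the tolyl methyl, which the sulfinyl-directed and much more acidic diarylmethane position secures, and it needs oxygen to attack carbon rather than sulfur, which the five-membered closure favours; one equivalent of base protects the product from eliminative ring opening.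

Step 14
Reactants: 25 the heptakis(methoxymethyl) ether
Product: 26 5-[(2R,3R)-5-[(2S,3S)-6-hydroxy-2-(4-hydroxyphenyl)-4-[(E)-2-(4-hydroxyphenyl)ethenyl]-2,3-dihydro-1-benzofuran-3-yl]-7-hydroxy-2-(4-hydroxyphenyl)-2,3-dihydro-1-benzofuran-3-yl]benzene-1,3-diol (CNP0172909.1)
Conditions: HCl (aq, 3 M), i-PrOH/THF, 45 °C
Reagents that add atoms: none
Why: acid-catalysed hydrolysis of aryl methoxymethyl acetals, mild enough that the stilbene and both trans-dihydrobenzofurans should survive; no stereocentre is touched.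

**Compound list**

1 | 5-bromo-2-hydroxy-3-methoxybenzaldehyde | COc1cc(Br)cc(C=O)c1O | starting material
2 | 1-(chloromethyl)-4-methoxybenzene | COc1ccc(CCl)cc1 | starting material
3 | 5-bromo-3-methoxy-2-[(4-methoxyphenyl)methoxy]benzaldehyde | COc1ccc(COc2c(OC)cc(Br)cc2C=O)cc1 | intermediate
4 | 1-bromo-3,5-dimethoxybenzene | COc1cc(OC)cc(Br)c1 | starting material
5 | (3,5-dimethoxyphenyl)magnesium bromide | COc1cc(OC)cc([Mg]Br)c1 | intermediate
6 | {5-bromo-3-methoxy-2-[(4-methoxyphenyl)methoxy]phenyl}(3,5-dimethoxyphenyl)methanol (racemic) | COc1ccc(COc2c(OC)cc(Br)cc2C(O)c2cc(OC)cc(OC)c2)cc1 | intermediate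
7 | {5-bromo-3-methoxy-2-[(4-methoxyphenyl)methoxy]phenyl}(3,5-dimethoxyphenyl)methanone | COc1ccc(COc2c(OC)cc(Br)cc2C(=O)c2cc(OC)cc(OC)c2)cc1 | intermediate
8 | hydrazone of ketone 7 | COc1ccc(COc2c(OC)cc(Br)cc2C(=NN)c2cc(OC)cc(OC)c2)cc1 | intermediate
9 | 5-bromo-1-[diazo(3,5-dimethoxyphenyl)methyl]-3-methoxy-2-[(4-methoxyphenyl)methoxy]benzene | COc1ccc(COc2c(OC)cc(Br)cc2C(=[N+]=[N-])c2cc(OC)cc(OC)c2)cc1 | intermediate
10 | (2S,3R)-5-bromo-3-(3,5-dimethoxyphenyl)-7-methoxy-2-(4-methoxyphenyl)-2,3-dihydro-1-benzofuran (cis) | Brc1cc(OC)c2c(c1)[C@@H](c1cc(OC)cc(OC)c1)[C@@H](c1ccc(OC)cc1)O2 | intermediate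
11 | 5-[(2R,3R)-5-bromo-7-hydroxy-2-(4-hydroxyphenyl)-2,3-dihydro-1-benzofuran-3-yl]benzene-1,3-diol (trans) | Brc1cc(O)c2c(c1)[C@@H](c1cc(O)cc(O)c1)[C@H](c1ccc(O)cc1)O2 | intermediate
12 | (2R,3R)-5-bromo-3-[3,5-bis(methoxymethoxy)phenyl]-7-(methoxymethoxy)-2-[4-(methoxymethoxy)phenyl]-2,3-dihydro-1-benzofuran | Brc1cc(OCOC)c2c(c1)[C@@H](c1cc(OCOC)cc(OCOC)c1)[C@H](c1ccc(OCOC)cc1)O2 | intermediate
13 | 3,5-dibromo-4-methylphenol | Cc1c(Br)cc(O)cc1Br | starting material
14 | 1,3-dibromo-5-(methoxymethoxy)-2-methylbenzene | Cc1c(Br)cc(OCOC)cc1Br | intermediate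
15 | [3-bromo-5-(methoxymethoxy)-2-methylphenyl]magnesium chloride | Cc1c(Br)cc(OCOC)cc1[Mg]Cl | intermediate
16 | 1-bromo-5-(methoxymethoxy)-2-methyl-3-[(S)-(4-methylphenyl)sulfinyl]benzene | Cc1ccc(cc1)[S@](=O)c1cc(OCOC)cc(Br)c1C | intermediate
17 | 4-(methoxymethoxy)benzaldehyde | COCOc1ccc(C=O)cc1 | starting material
18 | 1-ethenyl-4-(methoxymethoxy)benzene | COCOc1ccc(C=C)cc1 | intermediate
19 | 5-(methoxymethoxy)-1-{(E)-2-[4-(methoxymethoxy)phenyl]ethenyl}-2-methyl-3-[(S)-(4-methylphenyl)sulfinyl]benzene | Cc1ccc(cc1)[S@](=O)c1cc(OCOC)cc(/C=C/c2ccc(OCOC)cc2)c1C | intermediate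
20 | benzylic lithium reagent of 19 (lithium on the former methyl carbon) | Cc1ccc(cc1)[S@](=O)c1cc(OCOC)cc(/C=C/c2ccc(OCOC)cc2)c1C[Li] | intermediate
21 | benzylic zinc chloride of 19 | Cc1ccc(cc1)[S@](=O)c1cc(OCOC)cc(/C=C/c2ccc(OCOC)cc2)c1C[Zn]Cl | intermediate
22 | (2R,3R)-3-[3,5-bis(methoxymethoxy)phenyl]-7-(methoxymethoxy)-2-[4-(methoxymethoxy)phenyl]-5-({4-(methoxymethoxy)-2-[(E)-2-[4-(methoxymethoxy)phenyl]ethenyl]-6-[(S)-(4-methylphenyl)sulfinyl]phenyl}methyl)-2,3-dihydro-1-benzofuran | Cc1ccc(cc1)[S@](=O)c1cc(OCOC)cc(/C=C/c2ccc(OCOC)cc2)c1Cc1cc(OCOC)c2c(c1)[C@@H](c1cc(OCOC)cc(OCOC)c1)[C@H](c1ccc(OCOC)cc1)O2 | intermediate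
23 | lithium carbanion of 22 (lithium on the diarylmethane carbon) | Cc1ccc(cc1)[S@](=O)c1cc(OCOC)cc(/C=C/c2ccc(OCOC)cc2)c1C([Li])c1cc(OCOC)c2c(c1)[C@@H](c1cc(OCOC)cc(OCOC)c1)[C@H](c1ccc(OCOC)cc1)O2 | intermediate
24 | lithium (1S,2S)-1-[4-(methoxymethoxy)phenyl]-2-[ring B aryl of 22]-2-[dihydrobenzofuran-5-yl unit of 22]ethan-1-olate | Cc1ccc(cc1)[S@](=O)c1cc(OCOC)cc(/C=C/c2ccc(OCOC)cc2)c1[C@H](c1cc(OCOC)c2c(c1)[C@@H](c1cc(OCOC)cc(OCOC)c1)[C@H](c1ccc(OCOC)cc1)O2)[C@@H](c1ccc(OCOC)cc1)O[Li] | intermediate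
25 | heptakis(methoxymethyl) ether of 26, (2S,3S) in ring C and (2R,3R) in ring F | COCOc1ccc(/C=C/c2cc(OCOC)cc3c2[C@H](c2cc(OCOC)c4c(c2)[C@@H](c2cc(OCOC)cc(OCOC)c2)[C@H](c2ccc(OCOC)cc2)O4)[C@@H](c2ccc(OCOC)cc2)O3)cc1 | intermediate
26 | 5-[(2R,3R)-5-[(2S,3S)-6-hydroxy-2-(4-hydroxyphenyl)-4-[(E)-2-(4-hydroxyphenyl)ethenyl]-2,3-dihydro-1-benzofuran-3-yl]-7-hydroxy-2-(4-hydroxyphenyl)-2,3-dihydro-1-benzofuran-3-yl]benzene-1,3-diol | Oc1ccc(/C=C/c2cc(O)cc3c2[C@H](c2cc(O)c4c(c2)[C@@H](c2cc(O)cc(O)c2)[C@H](c2ccc(O)cc2)O4)[C@@H](c2ccc(O)cc2)O3)cc1 | target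

**Step count and risks**

Total step count: 14. Longest linear sequence: 10 steps (steps 1–7, 12, 13, 14).

Steps most likely to fail:

1. Step 13 (Proposed new method). The lithium alkoxide may attack sulfur and cleave the C7a–S bond without forming the ether, or the addition may revert so that facial control by sulfur is eroded. Any excess base could also open ring C by elimination. The fallback uses known chemistry, sets out from 22 and returns at 25. Only the carbanion addition is run (LiN(i-Pr)2, THF, −78 °C; 17; NH4Cl quench at −78 °C), a documented reaction of o-sulfinyl benzyl carbanions with aldehydes, to give the hydroxy sulfoxide F1. Its sulfinyl group is exchanged for iodine by sulfoxide–magnesium exchange and iodination (i-PrMgCl·LiCl, THF, −50 °C; I2) to give the iodo alcohol F2. Ring C is then closed by intramolecular Ullmann O-arylation (CuI, 1,10-phenanthroline, Cs2CO3, toluene, 110 °C), giving 25.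

2. Step 12. Metallation may occur at C7–H of ring B, which lies between the sulfinyl and methoxymethoxy groups, instead of at the methyl group. The doubly ortho-substituted benzylic zinc reagent may also transmetallate slowly and homocouple. The fallback avoids benzylic metallation by decorating ring B after the union; it sets out from 14 and 12 and returns at 22. Radical bromination of 14 (NBS, AIBN, K2CO3, PhCF3, 85 °C) gives the benzylic bromide F3. Miyaura borylation of 12 (B2pin2, Pd(dppf)Cl2, KOAc, dioxane, 90 °C) gives the pinacol boronate F4. A Suzuki–Miyaura coupling selective for the benzylic C–Br bond (Pd(PPh3)4, K2CO3, THF/H2O, 60 °C) gives the dibromo diarylmethane F5. Exchange of one of the two equivalent bromines and Andersen sulfinylation (i-PrMgCl·LiCl; menthyl sulfinate as in step 9) gives the bromo sulfoxide F6, and a Heck reaction with 18 under the step 11 conditions gives 22.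

3. Step 14. Formaldehyde set free in acid may attack the electron-rich resorcinol-type rings, and protonation of the stilbene may lead to Friedel–Crafts closure onto ring E. The fallback sets out from 25 and returns at 26, and replaces hydrolysis by silyl exchange. TMSOTf and 2,2'-bipyridyl in CH3CN at 0 °C convert aryl methoxymethyl ethers into aryl trimethylsilyl ethers, giving the heptakis(trimethylsilyl) ether F7, which water at neutral pH hydrolyses to 26.

**Further compounds**

F1 | step 13 | (1S,2S)-1-[4-(methoxymethoxy)phenyl]-2-[ring B aryl of 22 with the (S)-sulfinyl group]-2-[dihydrobenzofuran-5-yl unit of 22]ethan-1-ol | Cc1ccc(cc1)[S@](=O)c1cc(OCOC)cc(/C=C/c2ccc(OCOC)cc2)c1[C@H](c1cc(OCOC)c2c(c1)[C@@H](c1cc(OCOC)cc(OCOC)c1)[C@H](c1ccc(OCOC)cc1)O2)[C@@H](c1ccc(OCOC)cc1)O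
F2 | step 13 | (1S,2S)-iodo alcohol: F1 with iodine in place of the sulfinyl group | Ic1cc(OCOC)cc(/C=C/c2ccc(OCOC)cc2)c1[C@H](c1cc(OCOC)c2c(c1)[C@@H](c1cc(OCOC)cc(OCOC)c1)[C@H](c1ccc(OCOC)cc1)O2)[C@@H](c1ccc(OCOC)cc1)O
F3 | step 12 | 1,3-dibromo-2-(bromomethyl)-5-(methoxymethoxy)benzene | BrCc1c(Br)cc(OCOC)cc1Br
F4 | step 12 | pinacol boronate of 12: (2R,3R)-3-[3,5-bis(methoxymethoxy)phenyl]-7-(methoxymethoxy)-2-[4-(methoxymethoxy)phenyl]-5-(4,4,5,5-tetramethyl-1,3,2-dioxaborolan-2-yl)-2,3-dihydro-1-benzofuran | CC1(C)OB(OC1(C)C)c1cc(OCOC)c2c(c1)[C@@H](c1cc(OCOC)cc(OCOC)c1)[C@H](c1ccc(OCOC)cc1)O2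
F5 | step 12 | (2R,3R)-5-{[2,6-dibromo-4-(methoxymethoxy)phenyl]methyl}-3-[3,5-bis(methoxymethoxy)phenyl]-7-(methoxymethoxy)-2-[4-(methoxymethoxy)phenyl]-2,3-dihydro-1-benzofuran | COCOc1cc(Br)c(Cc2cc(OCOC)c3c(c2)[C@@H](c2cc(OCOC)cc(OCOC)c2)[C@H](c2ccc(OCOC)cc2)O3)c(Br)c1
F6 | step 12 | bromo sulfoxide: 22 with bromine in place of the styryl group, (S) at sulfur | Cc1ccc(cc1)[S@](=O)c1cc(OCOC)cc(Br)c1Cc1cc(OCOC)c2c(c1)[C@@H](c1cc(OCOC)cc(OCOC)c1)[C@H](c1ccc(OCOC)cc1)O2
F7 | step 14 | heptakis(trimethylsilyl) ether of 26 | C[Si](C)(C)Oc1ccc(/C=C/c2cc(O[Si](C)(C)C)cc3c2[C@H](c2cc(O[Si](C)(C)C)c4c(c2)[C@@H](c2cc(O[Si](C)(C)C)cc(O[Si](C)(C)C)c2)[C@H](c2ccc(O[Si](C)(C)C)cc2)O4)[C@@H](c2ccc(O[Si](C)(C)C)cc2)O3)cc1
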